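The cyclohexane ring of the benzoxepane half is closed at C7–C8. Ring oxygen O1 on C9a stands 1,4 to carbinol carbon C7 (through C5a and C6), so C7 is carried as the carbonyl of a γ-lactone on O1. This temporary ring first steers the C5a quaternary centre and the C6 side chain. In the key step SmI2 converts a C8 iodide into an organosamarium that attacks the lactone carbonyl: the C7–C8 bond and the six-membered ring form, the C7–O1 bond breaks, and the C9a hydroxyl is freed for oxepane closure. The precursor is a trisubstituted butyrolactone bearing a 2-iodoethyl group, an epoxide side chain and the complete hydroazulene half.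

Key step: step 17

Locants: the right half is numbered as 1-benzoxepine (O1, C2, C3, C4, C5, C5a, C6, C7, C8, C9, C9a) and the left half as azulene, as in the name of 35; lactone intermediates carry oxolane locants.

Assumption: the ligand antipodes named in steps 2 and 10 are those expected by analogy with simpler substrates to give the (S) centres; should the opposite sense be found, the mirror-image ligand is used.

**Left half (steps 1–9)**

Step 1
Reactants: 1 2,4,4-trimethylcyclohex-2-en-1-one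
Product: 2 2,4,4-trimethylcyclohexa-2,5-dien-1-one
Conditions: IBX (2.5 equiv), DMSO/toluene, 80 °C
Reagents that add atoms: none
Why: IBX dehydrogenation of the enone through its enol should give the cross-conjugated dienone, whose unsubstituted enone arm is the acceptor needed in step 2.

Step 2
Reactants: 2 2,4,4-trimethylcyclohexa-2,5-dien-1-one; 3 but-3-en-1-ylmagnesium bromide
Product: 7 {[(1R,5S,6S)-5-(but-3-en-1-yl)-2,4,4-trimethylbicyclo[4.1.0]hept-2-en-1-yl]oxy}trimethylsilane, via dibutenylzinc 4 (not isolated), via zinc enolate 5 (not isolated), via silyl dienol ether 6 (not isolated)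
Conditions: 3, ZnCl2 (0.5 equiv), Et2O, then 1,4-dioxane, filter; Cu(OTf)2 (2 mol %), (R,S,S)-O,O'-(1,1'-binaphthyl-2,2'-diyl) N,N-bis(1-phenylethyl)phosphoramidite (4 mol %), 2, toluene, −30 °C; TMSOTf, −30 → 0 °C; Et2Zn, CH2I2, 0 °C → rt
Reagents that add atoms: trimethylsilyl triflate C[Si](C)(C)OS(=O)(=O)C(F)(F)F; diiodomethane ICI
Why: Copper–phosphoramidite-catalysed asymmetric conjugate addition of the dialkylzinc should occur at the β-carbon of the unsubstituted enone arm (the α-methyl enone is less electrophilic) with the ligand fixing the (S) centre, after which the zinc enolate is O-silylated and only the electron-rich silyl enol ether alkene is cyclopropanated anti to the butenyl group (Simmons–Smith reaction, Furukawa variant), a known tandem sequence.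

Step 3
Reactants: 7 {[(1R,5S,6S)-5-(but-3-en-1-yl)-2,4,4-trimethylbicyclo[4.1.0]hept-2-en-1-yl]oxy}trimethylsilane
Product: 9 (5S)-5-(but-3-en-1-yl)-2,4,4-trimethylcyclohepta-2,6-dien-1-one, via β-chloro ketone 8 (not isolated)
Conditions: FeCl3 (2.2 equiv), DMF, 0 °C → rt; then NaOAc, MeOH, 65 °C
Reagents that add atoms: none
Why: Saegusa–Ito ring expansion, in which FeCl3 oxidises the siloxycyclopropane to an oxy radical that cleaves the internal bond, chlorine transfer gives the β-chloro ketone and NaOAc eliminates HCl, should give the seven-membered cross-conjugated dienone with the stereocentre now γ to the carbonyl.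

Step 4
Reactants: 9 (5S)-5-(but-3-en-1-yl)-2,4,4-trimethylcyclohepta-2,6-dien-1-one
Product: 10 (5S)-2,4,4-trimethyl-5-(3-oxobutyl)cyclohepta-2,6-dien-1-one
Conditions: PdCl2 (10 mol %), CuCl, O2 (1 atm), DMF/H2O, rt
Reagents that add atoms: water O
Why: Tsuji–Wacker oxidation is selective for the terminal alkene (Markovnikov) and should leave the electron-poor dienone untouched.

Step 5
Reactants: 10 (5S)-2,4,4-trimethyl-5-(3-oxobutyl)cyclohepta-2,6-dien-1-one
Product: 11 (1S,3aS,8aS)-1-hydroxy-1,4,4,6-tetramethyl-2,3,3a,4,8,8a-hexahydroazulen-7(1H)-one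
Conditions: SmI2 (2.2 equiv), HMPA, t-BuOH, THF, −78 °C
Reagents that add atoms: none
Why: SmI2 ketyl–olefin (reductive ketone–enone) cyclisation in the 5-exo-trig mode onto the unsubstituted enone should give the cis-fused hydroazulene, because the tether on C3a delivers to the same face of C8a and the samarium-bound oxygen stays anti to the C8a–C8 bond (hydroxyl exo, methyl endo), while the methyl-substituted enone survives since its β-carbon is hindered and would need a 6-exo attack.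

Step 6
Reactants: 11 (1S,3aS,8aS)-1-hydroxy-1,4,4,6-tetramethyl-2,3,3a,4,8,8a-hexahydroazulen-7(1H)-one
Product: 12 (1S,3aS,7R,8aS)-1,4,4,6-tetramethyl-1,2,3,3a,4,7,8,8a-octahydroazulene-1,7-diol
Conditions: NaBH4, CeCl3·7H2O, MeOH, −78 °C
Reagents that add atoms: none
Why: Luche 1,2-reduction, in which hydride should attack C7 from the convex face of the cis-fused bicycle (the concave face is shielded by the endo 1-methyl group and the cyclopentane), places the hydroxyl on the concave face as step 7 requires.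

Step 7
Reactants: 12 (1S,3aS,7R,8aS)-1,4,4,6-tetramethyl-1,2,3,3a,4,7,8,8a-octahydroazulene-1,7-diol
Product: 14 2-[(1S,3aS,5R,8aS)-1-hydroxy-1,4,4,6-tetramethyl-1,2,3,3a,4,5,8,8a-octahydroazulen-5-yl]-N,N-dimethylacetamide, via ketene N,O-acetal 13 (not isolated)
Conditions: MeC(OMe)2NMe2, xylene, 140 °C
Reagents that add atoms: N,N-dimethylacetamide dimethyl acetal COC(C)(OC)N(C)C
Why: Eschenmoser–Claisen rearrangement of the ketene N,O-acetal formed at the secondary allylic hydroxyl is a suprafacial [3,3] shift that should transfer the C7 configuration to C5 (new C–C bond on the face that carried oxygen) and place the double bond at C6–C7, the tertiary alcohol being unable to rearrange.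

Step 8
Reactants: 14 2-[(1S,3aS,5R,8aS)-1-hydroxy-1,4,4,6-tetramethyl-1,2,3,3a,4,5,8,8a-octahydroazulen-5-yl]-N,N-dimethylacetamide
Product: 15 (1S,3aS,5R,8aS)-5-(2-hydroxyethyl)-1,4,4,6-tetramethyl-1,2,3,3a,4,5,8,8a-octahydroazulen-1-ol
Conditions: LiEt3BH, THF, 0 °C → rt; then NaOH, H2O2
Reagents that add atoms: none
Why: LiEt3BH reduces tertiary amides to primary alcohols by C–N cleavage and should not touch the trisubstituted alkene.

Step 9
Reactants: 15 (1S,3aS,5R,8aS)-5-(2-hydroxyethyl)-1,4,4,6-tetramethyl-1,2,3,3a,4,5,8,8a-octahydroazulen-1-ol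
Product: 17 {[(1S,3aS,5R,8aS)-5-(2-iodoethyl)-1,4,4,6-tetramethyl-1,2,3,3a,4,5,8,8a-octahydroazulen-1-yl]oxy}trimethylsilane, via iodo alcohol 16 (not isolated)
Conditions: I2, PPh3, imidazole, CH2Cl2, 0 °C; then TMSCl, rt
Reagents that add atoms: iodine II; chlorotrimethylsilane C[Si](C)(C)Cl
Why: Appel-type iodination (Garegg–Samuelsson conditions) is selective for the primary alcohol, and N-silylimidazole formed from TMSCl should then cap the tertiary alcohol so that it cannot quench the enolate in step 14.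

**Right half (steps 10–13)**

Step 10
Reactants: 18 3-[(tert-butyldimethylsilyl)oxy]propanal; 19 methyl propiolate
Product: 21 methyl (4S)-6-[(tert-butyldimethylsilyl)oxy]-4-hydroxyhex-2-ynoate, via zinc alkynylide 20 (not isolated)
Conditions: Me2Zn, (R,R)-ProPhenol (10 mol %), Ph3P=O (20 mol %), toluene, 0 °C
Reagents that add atoms: none
Why: Zinc–ProPhenol-catalysed asymmetric alkynylation of the aldehyde by the zinc alkynylide of methyl propiolate should set the (S) carbinol, the dinuclear zinc catalyst selecting the aldehyde face; this centre becomes C9a and controls all others of the carbocycle.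

Step 11
Reactants: 21 methyl (4S)-6-[(tert-butyldimethylsilyl)oxy]-4-hydroxyhex-2-ynoate; 22 5-bromo-2-methylpent-2-ene
Product: 25 (5S)-5-{2-[(tert-butyldimethylsilyl)oxy]ethyl}-4-(4-methylpent-3-en-1-yl)furan-2(5H)-one, via homoprenyl Grignard 23 (not isolated), via Z-hydroxy enoate 24 (not isolated)
Conditions: 22, Mg, THF; CuI, THF, −78 → −40 °C; then aq NH4Cl, rt
Reagents that add atoms: none
Why: Syn carbocupration (conjugate addition) of the ynoate places the new alkyl group trans to the ester, so the γ-oxygen is cis to the ester and should lactonise to the β-substituted butenolide without touching the stereocentre.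

Step 12
Reactants: 25 (5S)-5-{2-[(tert-butyldimethylsilyl)oxy]ethyl}-4-(4-methylpent-3-en-1-yl)furan-2(5H)-one
Product: 27 (4S,5S)-5-{2-[(tert-butyldimethylsilyl)oxy]ethyl}-4-methyl-4-(4-methylpent-3-en-1-yl)oxolan-2-one, via silyl ketene acetal 26 (not isolated)
Conditions: Me2CuLi (from MeLi, CuI), TMSCl, THF, −78 → −30 °C; then 1 M HCl
Reagents that add atoms: methyllithium C[Li]
Why: TMSCl-accelerated cuprate conjugate addition to the butenolide should create the quaternary centre with methyl entering anti to the C5 substituent of the five-membered ring (1,2-induction), giving (4S).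

Step 13
Reactants: 27 (4S,5S)-5-{2-[(tert-butyldimethylsilyl)oxy]ethyl}-4-methyl-4-(4-methylpent-3-en-1-yl)oxolan-2-one
Product: 28 (4S,5S)-5-{2-[(tert-butyldimethylsilyl)oxy]ethyl}-4-{2-[(2S)-3,3-dimethyloxiran-2-yl]ethyl}-4-methyloxolan-2-one
Conditions: L-fructose-derived Shi ketone (30 mol %), Oxone (2KHSO5·KHSO4·K2SO4), K2CO3, Bu4NHSO4, MeCN/dimethoxymethane/aq buffer, 0 °C
Reagents that add atoms: potassium peroxymonosulfate [K+].[O-]S(=O)(=O)OO
Why: Shi asymmetric epoxidation of the only alkene present (trisubstituted) through the spiro dioxirane transition state should give the (S)-epoxide under reagent control, the lactone and silyl ether being inert to the dioxirane.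

**Union and endgame (steps 14–19)**

Step 14
Reactants: 28 (4S,5S)-5-{2-[(tert-butyldimethylsilyl)oxy]ethyl}-4-{2-[(2S)-3,3-dimethyloxiran-2-yl]ethyl}-4-methyloxolan-2-one; 17 {[(1S,3aS,5R,8aS)-5-(2-iodoethyl)-1,4,4,6-tetramethyl-1,2,3,3a,4,5,8,8a-octahydroazulen-1-yl]oxy}trimethylsilane
Product: 30 (3S,4S,5S)-5-{2-[(tert-butyldimethylsilyl)oxy]ethyl}-4-{2-[(2S)-3,3-dimethyloxiran-2-yl]ethyl}-4-methyl-3-{2-[(1S,3aS,5R,8aS)-1,4,4,6-tetramethyl-1-[(trimethylsilyl)oxy]-1,2,3,3a,4,5,8,8a-octahydroazulen-5-yl]ethyl}oxolan-2-one, via lithium enolate 29 (not isolated)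
Conditions: LiN(iPr)2, THF, −78 °C; then 17, HMPA, −78 → −30 °C
Reagents that add atoms: none
Why: Lithium enolate alkylation of the γ-lactone by the primary iodide should occur trans to the C5 substituent and on the face of the smaller 4-methyl group, setting (3S), while HMPA raises enolate reactivity and, by sequestering lithium, keeps the unactivated epoxide from being opened.

Step 15
Reactants: 30 (3S,4S,5S)-5-{2-[(tert-butyldimethylsilyl)oxy]ethyl}-4-{2-[(2S)-3,3-dimethyloxiran-2-yl]ethyl}-4-methyl-3-{2-[(1S,3aS,5R,8aS)-1,4,4,6-tetramethyl-1-[(trimethylsilyl)oxy]-1,2,3,3a,4,5,8,8a-octahydroazulen-5-yl]ethyl}oxolan-2-one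
Product: 31 (3S,4S,5S)-4-{2-[(2S)-3,3-dimethyloxiran-2-yl]ethyl}-5-(2-hydroxyethyl)-3-{2-[(1S,3aS,5R,8aS)-1-hydroxy-1,4,4,6-tetramethyl-1,2,3,3a,4,5,8,8a-octahydroazulen-5-yl]ethyl}-4-methyloxolan-2-one
Conditions: Bu4NF, AcOH, THF, 0 °C → rt
Reagents that add atoms: none
Why: Fluoride should cleave both silyl ethers in one operation, the acetic acid buffer keeping the lactone and the epoxide from base-mediated attack.

Step 16
Reactants: 31 (3S,4S,5S)-4-{2-[(2S)-3,3-dimethyloxiran-2-yl]ethyl}-5-(2-hydroxyethyl)-3-{2-[(1S,3aS,5R,8aS)-1-hydroxy-1,4,4,6-tetramethyl-1,2,3,3a,4,5,8,8a-octahydroazulen-5-yl]ethyl}-4-methyloxolan-2-one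
Product: 32 (3S,4S,5S)-4-{2-[(2S)-3,3-dimethyloxiran-2-yl]ethyl}-3-{2-[(1S,3aS,5R,8aS)-1-hydroxy-1,4,4,6-tetramethyl-1,2,3,3a,4,5,8,8a-octahydroazulen-5-yl]ethyl}-5-(2-iodoethyl)-4-methyloxolan-2-one
Conditions: I2, PPh3, imidazole, CH2Cl2, 0 °C
Reagents that add atoms: iodine II
Why: Appel-type iodination of the primary alcohol under imidazole buffering should leave the tertiary alcohol, the epoxide and the lactone unchanged.

Step 17
Reactants: 32 (3S,4S,5S)-4-{2-[(2S)-3,3-dimethyloxiran-2-yl]ethyl}-3-{2-[(1S,3aS,5R,8aS)-1-hydroxy-1,4,4,6-tetramethyl-1,2,3,3a,4,5,8,8a-octahydroazulen-5-yl]ethyl}-5-(2-iodoethyl)-4-methyloxolan-2-one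
Product: 33 (2S,3S,4S)-3-{2-[(2S)-3,3-dimethyloxiran-2-yl]ethyl}-4-hydroxy-2-{2-[(1S,3aS,5R,8aS)-1-hydroxy-1,4,4,6-tetramethyl-1,2,3,3a,4,5,8,8a-octahydroazulen-5-yl]ethyl}-3-methylcyclohexan-1-one
Conditions: SmI2 (2.5 equiv), Fe(dbm)3 (iron tris(dibenzoylmethanate), 2 mol %), THF, −30 → 0 °C; then pH 7 buffer
Reagents that add atoms: none
Why: Two single-electron transfers from divalent samarium (Fe(dbm)3 as electron-transfer catalyst) should turn the primary C–I bond into an alkylsamarium at C8, which adds to the lactone carbonyl C7 through a five-membered array (C8, C9, C9a, O1, C7), and the resulting 7-oxabicyclo[2.2.1]heptan-1-olate collapses by expelling O1, so the acyl group moves from oxygen to carbon. The closest known reaction type is the samarium-Barbier intramolecular nucleophilic acyl substitution of halo esters and halo lactones that carry the halide in the alkoxy part. The ring closed is the cyclohexane (C5a, C6, C7, C8, C9, C9a), by 6-exo-trig attack on the carbonyl counted through carbon (5-exo-trig counted through O1), with the temporary lactone ring opened in the same event. No new stereocentre is created: C9a keeps its configuration because its C–O bond is untouched, C5a is quaternary, and C6, now α to the ketone, sits in the equatorial arrangement set in step 14, which is also the thermodynamic one. The step needs acyl transfer to outrun protonation of the organosamarium and needs the epoxide, the product ketone and the alkene to survive; the short intramolecular path, the absence of a proton donor and of HMPA, the low temperature and the inertness of unactivated epoxides and dialkyl ketones to SmI2 in THF should secure this.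

Step 18
Reactants: 33 (2S,3S,4S)-3-{2-[(2S)-3,3-dimethyloxiran-2-yl]ethyl}-4-hydroxy-2-{2-[(1S,3aS,5R,8aS)-1-hydroxy-1,4,4,6-tetramethyl-1,2,3,3a,4,5,8,8a-octahydroazulen-5-yl]ethyl}-3-methylcyclohexan-1-one
Product: 34 (3S,5aS,6S,9aS)-3-hydroxy-6-{2-[(1S,3aS,5R,8aS)-1-hydroxy-1,4,4,6-tetramethyl-1,2,3,3a,4,5,8,8a-octahydroazulen-5-yl]ethyl}-2,2,5a-trimethyloctahydro-1-benzoxepin-7(2H)-one
Conditions: (CF3)2CHOH, 0 °C → rt
Reagents that add atoms: none
Why: 7-endo-tet epoxide opening (the biomimetic mode), in which hydrogen-bond activation by the fluorinated alcohol gives a loose cation-like transition state, should direct the C9a hydroxyl to the tertiary epoxide carbon, while C3 keeps its C–O bond and becomes the (3S) alcohol and the trans ring fusion is already fixed.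

Step 19
Reactants: 34 (3S,5aS,6S,9aS)-3-hydroxy-6-{2-[(1S,3aS,5R,8aS)-1-hydroxy-1,4,4,6-tetramethyl-1,2,3,3a,4,5,8,8a-octahydroazulen-5-yl]ethyl}-2,2,5a-trimethyloctahydro-1-benzoxepin-7(2H)-one
Product: 35 (3S,5aS,6S,7R,9aS)-6-{2-[(1S,3aS,5R,8aS)-1-hydroxy-1,4,4,6-tetramethyl-1,2,3,3a,4,5,8,8a-octahydroazulen-5-yl]ethyl}-2,2,5a,7-tetramethyldecahydro-1-benzoxepine-3,7-diol
Conditions: MeLi, CeCl3, THF, −78 °C
Reagents that add atoms: methyllithium C[Li]
Why: Organocerium addition to the hindered, enolisable ketone should come from the equatorial direction, anti to the axial 5a-methyl group, giving the axial (7R) tertiary alcohol with equatorial methyl, the free hydroxyls being carried as alkoxides.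

**Compound list**

1 | 2,4,4-trimethylcyclohex-2-en-1-one | CC1=CC(C)(C)CCC1=O | starting material
2 | 2,4,4-trimethylcyclohexa-2,5-dien-1-one | CC1=CC(C)(C)C=CC1=O | intermediate
3 | but-3-en-1-ylmagnesium bromide | C=CCC[Mg]Br | starting material
4 | di(but-3-en-1-yl)zinc | C=CCC[Zn]CCC=C | intermediate
5 | but-3-en-1-ylzinc enolate of (5S)-5-(but-3-en-1-yl)-2,4,4-trimethylcyclohex-2-en-1-one | C=CCC[C@H]1C=C(O[Zn]CCC=C)C(C)=CC1(C)C | intermediate
6 | {[(3S)-3-(but-3-en-1-yl)-4,4,6-trimethylcyclohexa-1,5-dien-1-yl]oxy}trimethylsilane | C=CCC[C@H]1C=C(O[Si](C)(C)C)C(C)=CC1(C)C | intermediate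
7 | {[(1R,5S,6S)-5-(but-3-en-1-yl)-2,4,4-trimethylbicyclo[4.1.0]hept-2-en-1-yl]oxy}trimethylsilane | C=CCC[C@H]1[C@@H]2C[C@]2(O[Si](C)(C)C)C(C)=CC1(C)C | intermediate
8 | (5R)-5-(but-3-en-1-yl)-6-chloro-2,4,4-trimethylcyclohept-2-en-1-one (either C6 epimer) | C=CCC[C@H]1C(Cl)CC(=O)C(C)=CC1(C)C | intermediate
9 | (5S)-5-(but-3-en-1-yl)-2,4,4-trimethylcyclohepta-2,6-dien-1-one | C=CCC[C@H]1C=CC(=O)C(C)=CC1(C)C | intermediate
10 | (5S)-2,4,4-trimethyl-5-(3-oxobutyl)cyclohepta-2,6-dien-1-one | CC(=O)CC[C@H]1C=CC(=O)C(C)=CC1(C)C | intermediate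
11 | (1S,3aS,8aS)-1-hydroxy-1,4,4,6-tetramethyl-2,3,3a,4,8,8a-hexahydroazulen-7(1H)-one | CC1=CC(C)(C)[C@H]2CC[C@](C)(O)[C@H]2CC1=O | intermediate
12 | (1S,3aS,7R,8aS)-1,4,4,6-tetramethyl-1,2,3,3a,4,7,8,8a-octahydroazulene-1,7-diol | CC1=CC(C)(C)[C@H]2CC[C@](C)(O)[C@H]2C[C@H]1O | intermediate
13 | (1S,3aS,7R,8aS)-7-{[1-(dimethylamino)ethenyl]oxy}-1,4,4,6-tetramethyl-1,2,3,3a,4,7,8,8a-octahydroazulen-1-ol | CC1=CC(C)(C)[C@H]2CC[C@](C)(O)[C@H]2C[C@H]1OC(=C)N(C)C | intermediate
14 | 2-[(1S,3aS,5R,8aS)-1-hydroxy-1,4,4,6-tetramethyl-1,2,3,3a,4,5,8,8a-octahydroazulen-5-yl]-N,N-dimethylacetamide | CC1=CC[C@H]2[C@H](CC[C@]2(C)O)C(C)(C)[C@@H]1CC(=O)N(C)C | intermediate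
15 | (1S,3aS,5R,8aS)-5-(2-hydroxyethyl)-1,4,4,6-tetramethyl-1,2,3,3a,4,5,8,8a-octahydroazulen-1-ol | CC1=CC[C@H]2[C@H](CC[C@]2(C)O)C(C)(C)[C@@H]1CCO | intermediate
16 | (1S,3aS,5R,8aS)-5-(2-iodoethyl)-1,4,4,6-tetramethyl-1,2,3,3a,4,5,8,8a-octahydroazulen-1-ol | CC1=CC[C@H]2[C@H](CC[C@]2(C)O)C(C)(C)[C@@H]1CCI | intermediate
17 | {[(1S,3aS,5R,8aS)-5-(2-iodoethyl)-1,4,4,6-tetramethyl-1,2,3,3a,4,5,8,8a-octahydroazulen-1-yl]oxy}trimethylsilane | CC1=CC[C@H]2[C@H](CC[C@]2(C)O[Si](C)(C)C)C(C)(C)[C@@H]1CCI | intermediate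
18 | 3-[(tert-butyldimethylsilyl)oxy]propanal | O=CCCO[Si](C)(C)C(C)(C)C | starting material
19 | methyl propiolate | C#CC(=O)OC | starting material
20 | methyl 3-(methylzincio)prop-2-ynoate | COC(=O)C#C[Zn]C | intermediate
21 | methyl (4S)-6-[(tert-butyldimethylsilyl)oxy]-4-hydroxyhex-2-ynoate | COC(=O)C#C[C@@H](O)CCO[Si](C)(C)C(C)(C)C | intermediate
22 | 5-bromo-2-methylpent-2-ene | CC(C)=CCCBr | starting material
23 | (4-methylpent-3-en-1-yl)magnesium bromide | CC(C)=CCC[Mg]Br | intermediate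
24 | methyl (2Z)-3-[(1S)-3-[(tert-butyldimethylsilyl)oxy]-1-hydroxypropyl]-7-methylocta-2,6-dienoate | COC(=O)/C=C(/CCC=C(C)C)[C@@H](O)CCO[Si](C)(C)C(C)(C)C | intermediate
25 | (5S)-5-{2-[(tert-butyldimethylsilyl)oxy]ethyl}-4-(4-methylpent-3-en-1-yl)furan-2(5H)-one | O=C1C=C(CCC=C(C)C)[C@H](CCO[Si](C)(C)C(C)(C)C)O1 | intermediate
26 | {[(4S,5S)-5-{2-[(tert-butyldimethylsilyl)oxy]ethyl}-4-methyl-4-(4-methylpent-3-en-1-yl)-4,5-dihydrofuran-2-yl]oxy}trimethylsilane | C[Si](C)(C)OC1=C[C@](C)(CCC=C(C)C)[C@H](CCO[Si](C)(C)C(C)(C)C)O1 | intermediate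
27 | (4S,5S)-5-{2-[(tert-butyldimethylsilyl)oxy]ethyl}-4-methyl-4-(4-methylpent-3-en-1-yl)oxolan-2-one | O=C1C[C@](C)(CCC=C(C)C)[C@H](CCO[Si](C)(C)C(C)(C)C)O1 | intermediate
28 | (4S,5S)-5-{2-[(tert-butyldimethylsilyl)oxy]ethyl}-4-{2-[(2S)-3,3-dimethyloxiran-2-yl]ethyl}-4-methyloxolan-2-one | O=C1C[C@](C)(CC[C@@H]2OC2(C)C)[C@H](CCO[Si](C)(C)C(C)(C)C)O1 | intermediate
29 | lithium enolate of 28 | [Li]OC1=C[C@](C)(CC[C@@H]2OC2(C)C)[C@H](CCO[Si](C)(C)C(C)(C)C)O1 | intermediate
30 | (3S,4S,5S)-5-{2-[(tert-butyldimethylsilyl)oxy]ethyl}-4-{2-[(2S)-3,3-dimethyloxiran-2-yl]ethyl}-4-methyl-3-{2-[(1S,3aS,5R,8aS)-1,4,4,6-tetramethyl-1-[(trimethylsilyl)oxy]-1,2,3,3a,4,5,8,8a-octahydroazulen-5-yl]ethyl}oxolan-2-one | CC1=CC[C@H]2[C@H](CC[C@]2(C)O[Si](C)(C)C)C(C)(C)[C@@H]1CC[C@@H]3C(=O)O[C@@H](CCO[Si](C)(C)C(C)(C)C)[C@@]3(C)CC[C@@H]4OC4(C)C | intermediate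
31 | (3S,4S,5S)-4-{2-[(2S)-3,3-dimethyloxiran-2-yl]ethyl}-5-(2-hydroxyethyl)-3-{2-[(1S,3aS,5R,8aS)-1-hydroxy-1,4,4,6-tetramethyl-1,2,3,3a,4,5,8,8a-octahydroazulen-5-yl]ethyl}-4-methyloxolan-2-one | CC1=CC[C@H]2[C@H](CC[C@]2(C)O)C(C)(C)[C@@H]1CC[C@@H]3C(=O)O[C@@H](CCO)[C@@]3(C)CC[C@@H]4OC4(C)C | intermediate
32 | (3S,4S,5S)-4-{2-[(2S)-3,3-dimethyloxiran-2-yl]ethyl}-3-{2-[(1S,3aS,5R,8aS)-1-hydroxy-1,4,4,6-tetramethyl-1,2,3,3a,4,5,8,8a-octahydroazulen-5-yl]ethyl}-5-(2-iodoethyl)-4-methyloxolan-2-one | CC1=CC[C@H]2[C@H](CC[C@]2(C)O)C(C)(C)[C@@H]1CC[C@@H]3C(=O)O[C@@H](CCI)[C@@]3(C)CC[C@@H]4OC4(C)C | intermediate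
33 | (2S,3S,4S)-3-{2-[(2S)-3,3-dimethyloxiran-2-yl]ethyl}-4-hydroxy-2-{2-[(1S,3aS,5R,8aS)-1-hydroxy-1,4,4,6-tetramethyl-1,2,3,3a,4,5,8,8a-octahydroazulen-5-yl]ethyl}-3-methylcyclohexan-1-one | CC1=CC[C@H]2[C@H](CC[C@]2(C)O)C(C)(C)[C@@H]1CC[C@@H]3C(=O)CC[C@H](O)[C@@]3(C)CC[C@@H]4OC4(C)C | intermediate
34 | (3S,5aS,6S,9aS)-3-hydroxy-6-{2-[(1S,3aS,5R,8aS)-1-hydroxy-1,4,4,6-tetramethyl-1,2,3,3a,4,5,8,8a-octahydroazulen-5-yl]ethyl}-2,2,5a-trimethyloctahydro-1-benzoxepin-7(2H)-one | CC1=CC[C@H]2[C@H](CC[C@]2(C)O)C(C)(C)[C@@H]1CC[C@H]1[C@]2(C)CC[C@H](O)C(C)(C)O[C@H]2CCC1=O | intermediate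
35 | (3S,5aS,6S,7R,9aS)-6-{2-[(1S,3aS,5R,8aS)-1-hydroxy-1,4,4,6-tetramethyl-1,2,3,3a,4,5,8,8a-octahydroazulen-5-yl]ethyl}-2,2,5a,7-tetramethyldecahydro-1-benzoxepine-3,7-diol (CNP0183476.2) | CC1=CC[C@H]2[C@H](CC[C@]2(C)O)C(C)(C)[C@@H]1CC[C@H]1[C@]2(C)CC[C@H](O)C(C)(C)O[C@H]2CC[C@@]1(C)O | target

**Totals**

Total step count: 19.
Longest linear sequence: 15 steps (steps 1–9, then 14–19); the right half adds 4 steps (10–13) before the union.

**Steps most likely to fail**

1. Step 17 (key step). What may go wrong: the alkylsamarium is protonated or lost before it reaches the lactone carbonyl, so that simple deiodination competes with acyl transfer. Fallback: starting from 32, the iodide is displaced with PhSO2Na in DMF to give phenyl sulfone F1. LiN(SiMe3)2 (THF, −78 → 0 °C) then generates the α-sulfonyl carbanion, which acylates itself on the lactone carbonyl (Dieckmann-type C-acylation of a sulfone, forming the same C7–C8 bond) to give β-keto sulfone F2. Reductive desulfonylation with aluminium amalgam, Al(Hg), in aqueous THF returns to the route at 33.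

2. Step 18. What may go wrong: the hydroxyl attacks the secondary epoxide carbon (6-exo mode), or the developing tertiary cation rearranges by hydride shift. Fallback: starting from 33, MeLi/CeCl3 is added first (as in step 19) to give epoxy triol F3. Et2Al(tmp) (diethylaluminium 2,2,6,6-tetramethylpiperidide) isomerises the epoxide to allylic alcohol F4 with the C3–O bond untouched. Hg(OCOCF3)2 then effects intramolecular Markovnikov alkoxymercuration of the 1,1-disubstituted alkene (7-exo-trig, with no six-membered alternative) to organomercurial F5, and NaBH4 demercuration arrives directly at 35.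

3. Step 14. What may go wrong: slow C-alkylation of the hindered enolate next to the quaternary centre, with E2 elimination of the iodide or enolate attack on the epoxide taking over. Fallback: starting from 14, silylation with N-(trimethylsilyl)imidazole gives silyl ether F6, which Cp2Zr(H)Cl reduces to aldehyde F7. Aldol addition of lithium enolate 29 (from 28) gives β-hydroxy lactone F8 with the same facial selectivity at C3 of the lactone. The hydroxyl is converted with 1,1'-thiocarbonyldiimidazole to thiocarbamate F9 and removed with Bu3SnH/AIBN (Barton–McCombie deoxygenation), returning to the route at 30.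

**Further compounds**

F1 | step 17 | (3S,4S,5S)-4-{2-[(2S)-3,3-dimethyloxiran-2-yl]ethyl}-3-{2-[(1S,3aS,5R,8aS)-1-hydroxy-1,4,4,6-tetramethyl-1,2,3,3a,4,5,8,8a-octahydroazulen-5-yl]ethyl}-4-methyl-5-[2-(phenylsulfonyl)ethyl]oxolan-2-one | CC1=CC[C@H]2[C@H](CC[C@]2(C)O)C(C)(C)[C@@H]1CC[C@@H]3C(=O)O[C@@H](CCS(=O)(=O)c5ccccc5)[C@@]3(C)CC[C@@H]4OC4(C)C
F2 | step 17 | (2S,3S,4S)-3-{2-[(2S)-3,3-dimethyloxiran-2-yl]ethyl}-4-hydroxy-2-{2-[(1S,3aS,5R,8aS)-1-hydroxy-1,4,4,6-tetramethyl-1,2,3,3a,4,5,8,8a-octahydroazulen-5-yl]ethyl}-3-methyl-6-(phenylsulfonyl)cyclohexan-1-one (either C6 epimer) | CC1=CC[C@H]2[C@H](CC[C@]2(C)O)C(C)(C)[C@@H]1CC[C@@H]3C(=O)C(S(=O)(=O)c5ccccc5)C[C@H](O)[C@@]3(C)CC[C@@H]4OC4(C)C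
F3 | step 18 | (1R,2S,3S,4S)-3-{2-[(2S)-3,3-dimethyloxiran-2-yl]ethyl}-2-{2-[(1S,3aS,5R,8aS)-1-hydroxy-1,4,4,6-tetramethyl-1,2,3,3a,4,5,8,8a-octahydroazulen-5-yl]ethyl}-1,3-dimethylcyclohexane-1,4-diol | CC1=CC[C@H]2[C@H](CC[C@]2(C)O)C(C)(C)[C@@H]1CC[C@H]3[C@](C)(CC[C@@H]4OC4(C)C)[C@@H](O)CC[C@@]3(C)O
F4 | step 18 | (1R,2S,3S,4S)-3-[(3S)-3-hydroxy-4-methylpent-4-en-1-yl]-2-{2-[(1S,3aS,5R,8aS)-1-hydroxy-1,4,4,6-tetramethyl-1,2,3,3a,4,5,8,8a-octahydroazulen-5-yl]ethyl}-1,3-dimethylcyclohexane-1,4-diol | CC1=CC[C@H]2[C@H](CC[C@]2(C)O)C(C)(C)[C@@H]1CC[C@H]3[C@](C)(CC[C@H](O)C(C)=C)[C@@H](O)CC[C@@]3(C)O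
F5 | step 18 | organomercurial: 35 in which one C2 methyl group is CH2HgOCOCF3 (either C2 epimer) | CC1=CC[C@H]2[C@H](CC[C@]2(C)O)C(C)(C)[C@@H]1CC[C@H]1[C@]2(C)CC[C@H](O)C(C)(C[Hg]OC(=O)C(F)(F)F)O[C@H]2CC[C@@]1(C)O
F6 | step 14 | N,N-dimethyl-2-[(1S,3aS,5R,8aS)-1,4,4,6-tetramethyl-1-[(trimethylsilyl)oxy]-1,2,3,3a,4,5,8,8a-octahydroazulen-5-yl]acetamide | CC1=CC[C@H]2[C@H](CC[C@]2(C)O[Si](C)(C)C)C(C)(C)[C@@H]1CC(=O)N(C)C
F7 | step 14 | 2-[(1S,3aS,5R,8aS)-1,4,4,6-tetramethyl-1-[(trimethylsilyl)oxy]-1,2,3,3a,4,5,8,8a-octahydroazulen-5-yl]acetaldehyde | CC1=CC[C@H]2[C@H](CC[C@]2(C)O[Si](C)(C)C)C(C)(C)[C@@H]1CC=O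
F8 | step 14 | aldol adduct: 30 carrying a hydroxyl on the side-chain carbon attached to C3 of the lactone (either carbinol epimer) | CC1=CC[C@H]2[C@H](CC[C@]2(C)O[Si](C)(C)C)C(C)(C)[C@@H]1CC(O)[C@@H]3C(=O)O[C@@H](CCO[Si](C)(C)C(C)(C)C)[C@@]3(C)CC[C@@H]4OC4(C)C
F9 | step 14 | O-alkyl 1H-imidazole-1-carbothioate of F8 | CC1=CC[C@H]2[C@H](CC[C@]2(C)O[Si](C)(C)C)C(C)(C)[C@@H]1CC(OC(=S)n5ccnc5)[C@@H]3C(=O)O[C@@H](CCO[Si](C)(C)C(C)(C)C)[C@@]3(C)CC[C@@H]4OC4(C)C
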